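**Strategy.** The route rests on cutting the aryl ether bond O1–C8a of the chromanone and the methylene bridge. O1–C8a lies ortho to the C4 ketone on C4a, so C8a is the β-carbon of a vinylogous ester and can serve as an SNAr carbon. In one flask the lithium enolate of a 6-fluoro-2,4-dimethoxy-3-methylacetophenone adds to acetone and the tertiary alkoxide formed displaces fluoride, which builds the gem-dimethyl dihydropyranone ring. The fluorine, placed by symmetry, fixes the methyl group at C6 and leaves C8 free. After demethylation, C8 is joined to the Mannich base of the second acylphloroglucinol through an ortho-quinone methide.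

Key step: step 3

Remark: the target has no stereocentre and is achiral, so no stereocontrol is needed; ring atoms are numbered as in chroman-4-one (O1, C2, C3, C4, C4a, C5–C8, C8a), and 1 and 8 are taken as commercial.

**Step 1**
Reactants: 1 3,5-dimethoxy-4-methylbenzoic acid
Product: 2 5-fluoro-1,3-dimethoxy-2-methylbenzene
Conditions: Cu(OTf)2, [Cu(MeCN)4]BF4, TBAF·(t-BuOH)4, MeCN, 390 nm LEDs, 35 °C
Reagents that add atoms: tetrabutylammonium fluoride (tert-butanol complex) [F-].CCCC[N+](CCCC)(CCCC)CCCC
Why: Copper-LMCT aromatic decarboxylative fluorination: photolysis of the copper(II) carboxylate of 1 releases CO2, and the aryl radical is captured by copper and fluorinated by C–F reductive elimination at the former carboxyl carbon, which the mirror symmetry of 1 makes the only possible site.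

**Step 2**
Reactants: 2 5-fluoro-1,3-dimethoxy-2-methylbenzene
Product: 3 1-(6-fluoro-2,4-dimethoxy-3-methylphenyl)ethan-1-one
Conditions: AcCl, SnCl4, CH2Cl2, −10 → 0 °C
Reagents that add atoms: acetyl chloride CC(=O)Cl
Why: Friedel–Crafts acylation: the two free ring positions of 2 are equivalent and each is para to one methoxy group and ortho to the other, so only 3 can form, and SnCl4 at low temperature should spare the methyl ethers.

**Step 3**
Reactants: 3 1-(6-fluoro-2,4-dimethoxy-3-methylphenyl)ethan-1-one
Product: 6 5,7-dimethoxy-2,2,6-trimethylchroman-4-one, via lithium enolate 4 (not isolated), via lithium aldolate 5 (not isolated)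
Conditions: LiHMDS, THF, −78 °C; acetone (3 equiv); then DMPU, −78 → 25 °C
Reagents that add atoms: acetone CC(C)=O
Why: LiHMDS forms lithium enolate 4, which adds to acetone to give the tertiary aldolate 5; in THF–DMPU its alkoxide oxygen attacks the fluorine-bearing ring carbon ortho to the ketone, the Meisenheimer anion is delocalised into the C4 carbonyl, and loss of fluoride forms the O1–C8a bond. The closest known reaction types are the crossed aldol addition of a preformed lithium enolate to a ketone and the intramolecular SNAr etherification of ortho-fluoroaryl ketones used for chromones and xanthones. The dihydropyranone ring is closed in a 6-exo-trig addition–elimination at the aromatic carbon, and no stereocentre is formed. The step needs substitution to outrun retro-aldol cleavage and E1cB dehydration of 5: the excess of acetone returns any enolate set free by retro-aldol to 5, so that the irreversible loss of lithium fluoride is the main exit. It also needs attack at C–F and not at the other ortho carbon, which bears OMe, and the far better nucleofugality of fluoride and the higher electrophilicity of its carbon secure this. Because fluorine marks the future C8a, the methyl group can only end up at C6 and the free CH at C8.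

**Step 4**
Reactants: 6 5,7-dimethoxy-2,2,6-trimethylchroman-4-one
Product: 7 5,7-dihydroxy-2,2,6-trimethylchroman-4-one
Conditions: BBr3, CH2Cl2, −78 → 25 °C; then H2O
Reagents that add atoms: none
Why: Boron tribromide ether cleavage: the 5-OMe group is cleaved through the carbonyl chelate and the 7-OMe group at room temperature, while O1 is a poorly basic vinylogous ester oxygen whose cleavage would need a cation at C2 beta to the complexed carbonyl, so the ring should survive.

**Step 5**
Reactants: 8 2-methylbenzene-1,3,5-triol
Product: 9 1-(2,4,6-trihydroxy-3-methylphenyl)-2-methylpropan-1-one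
Conditions: i-PrCOCl, AlCl3, PhNO2–CH2Cl2, 0 → 40 °C
Reagents that add atoms: isobutyryl chloride CC(C)C(=O)Cl
Why: Friedel–Crafts C-acylation of the phloroglucinol: both free positions of 8 are equivalent and the first acyl group deactivates the ring against a second acylation.

**Step 6**
Reactants: 9 1-(2,4,6-trihydroxy-3-methylphenyl)-2-methylpropan-1-one
Product: 10 1-(2,6-dihydroxy-4-methoxy-3-methylphenyl)-2-methylpropan-1-one
Conditions: Me2SO4 (1 equiv), K2CO3 (1 equiv), acetone, 25 °C
Reagents that add atoms: dimethyl sulfate COS(=O)(=O)OC
Why: Williamson O-methylation: the 4-OH para to the acyl group is the most acidic and the only one not tied up in a hydrogen bond to the carbonyl, so one equivalent of dimethyl sulfate should alkylate it in preference to the chelated 2- and 6-OH groups.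

**Step 7**
Reactants: 10 1-(2,6-dihydroxy-4-methoxy-3-methylphenyl)-2-methylpropan-1-one
Product: 11 1-[3-[(dimethylamino)methyl]-2,6-dihydroxy-4-methoxy-5-methylphenyl]-2-methylpropan-1-one
Conditions: Eschenmoser's salt, MeCN, 0 → 25 °C; aq NaHCO3
Reagents that add atoms: N,N-dimethylmethyleneiminium iodide C=[N+](C)C.[I-]
Why: Mannich aminomethylation with a preformed iminium salt: the single free ring carbon of 10, between OMe and OH, is strongly activated, and the absence of base and heat keeps the product from eliminating the amine.

**Step 8**
Reactants: 11 1-[3-[(dimethylamino)methyl]-2,6-dihydroxy-4-methoxy-5-methylphenyl]-2-methylpropan-1-one; 7 5,7-dihydroxy-2,2,6-trimethylchroman-4-one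
Product: 13 mallopallidol, via ortho-quinone methide 12 (not isolated)
Conditions: 7 (1.5 equiv), 1,4-dioxane, 100 °C
Reagents that add atoms: none
Why: Thermal elimination of dimethylamine from the phenolic Mannich base gives ortho-quinone methide 12, which is trapped in a Friedel–Crafts-type conjugate addition by C8 of 7, its only free ring position, while fully substituted 11 cannot alkylate itself at carbon.

**Compound list**
1 | 3,5-dimethoxy-4-methylbenzoic acid | COc1cc(C(=O)O)cc(OC)c1C | starting material
2 | 5-fluoro-1,3-dimethoxy-2-methylbenzene | COc1cc(F)cc(OC)c1C | intermediate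
3 | 1-(6-fluoro-2,4-dimethoxy-3-methylphenyl)ethan-1-one | CC(=O)c1c(F)cc(OC)c(C)c1OC | intermediate
4 | lithium 1-(6-fluoro-2,4-dimethoxy-3-methylphenyl)ethen-1-olate (lithium enolate, not isolated) | [Li+].C=C([O-])c1c(F)cc(OC)c(C)c1OC | intermediate
5 | lithium 4-(6-fluoro-2,4-dimethoxy-3-methylphenyl)-2-methyl-4-oxobutan-2-olate (lithium aldolate, not isolated) | [Li+].CC(C)([O-])CC(=O)c1c(F)cc(OC)c(C)c1OC | intermediate
6 | 5,7-dimethoxy-2,2,6-trimethylchroman-4-one | COc1cc2OC(C)(C)CC(=O)c2c(OC)c1C | intermediate
7 | 5,7-dihydroxy-2,2,6-trimethylchroman-4-one | Cc1c(O)cc2OC(C)(C)CC(=O)c2c1O | intermediate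
8 | 2-methylbenzene-1,3,5-triol (2,4,6-trihydroxytoluene) | Cc1c(O)cc(O)cc1O | starting material
9 | 1-(2,4,6-trihydroxy-3-methylphenyl)-2-methylpropan-1-one | CC(C)C(=O)c1c(O)cc(O)c(C)c1O | intermediate
10 | 1-(2,6-dihydroxy-4-methoxy-3-methylphenyl)-2-methylpropan-1-one | CC(C)C(=O)c1c(O)cc(OC)c(C)c1O | intermediate
11 | 1-[3-[(dimethylamino)methyl]-2,6-dihydroxy-4-methoxy-5-methylphenyl]-2-methylpropan-1-one | CC(C)C(=O)c1c(O)c(CN(C)C)c(OC)c(C)c1O | intermediate
12 | 3-hydroxy-5-methoxy-4-methyl-6-methylidene-2-(2-methylpropanoyl)cyclohexa-2,4-dien-1-one (ortho-quinone methide, not isolated) | C=C1C(=O)C(C(=O)C(C)C)=C(O)C(C)=C1OC | intermediate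
13 | mallopallidol | COc1c(C)c(O)c(C(=O)C(C)C)c(O)c1Cc1c(O)c(C)c(O)c2c1OC(C)(C)CC2=O | target

**Step count.** Total: 8 steps. Longest linear sequence: 5 steps (steps 1, 2, 3, 4 and 8); steps 5–7 form the second branch.

**Steps most likely to fail**

Step 3. The aldolate may be lost by retro-aldol cleavage or E1cB dehydration faster than it substitutes the electron-rich fluoroarene. The product may also be enolised by remaining alkoxide and its new ring opened, which drains the base. In that case the oxygen would be placed first and the ring closed from the other side. Setting out from 3, fluoride is displaced by hydroxide (KOH, DMSO–H2O, 80 °C) to give 1-(6-hydroxy-2,4-dimethoxy-3-methylphenyl)ethan-1-one F1. A Kabbe condensation of this phenol with acetone (pyrrolidine, EtOH, reflux) then gives 6, where the route resumes. The position of the fluorine still fixes the regiochemistry.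

Step 1. Radical decarboxylation may be inefficient on this electron-rich acid, with protodecarboxylation or oxidation of the arene taking over. The fluoride would then be introduced by ionic chemistry. Setting out from 1, a Curtius rearrangement (DPPA, Et3N, toluene, 80 °C; then aq HCl) gives 3,5-dimethoxy-4-methylaniline F2. Diazotisation (NaNO2, aq HBF4, 0 °C) gives 3,5-dimethoxy-4-methylbenzenediazonium tetrafluoroborate F3, and Balz–Schiemann thermolysis of the dry salt returns to 2.

Step 4. The Lewis acid may open the pyranone ring at O1–C2, and re-closure through the freed 5-OH would scramble the methyl group between C6 and C8; cleavage of the 7-OMe group may also stay incomplete. The protecting group would then be changed before the ring is made. Setting out from 2, BBr3 in CH2Cl2 gives 5-fluoro-2-methylbenzene-1,3-diol F4, and BnBr with K2CO3 in DMF gives 1,3-bis(benzyloxy)-5-fluoro-2-methylbenzene F5. Acetylation with AcOH and trifluoroacetic anhydride gives 1-[2,4-bis(benzyloxy)-6-fluoro-3-methylphenyl]ethan-1-one F6. The aldol–SNAr conditions of step 3 then give 5,7-bis(benzyloxy)-2,2,6-trimethylchroman-4-one F7, and neutral hydrogenolysis (H2, Pd/C, EtOAc) returns to 7.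

**Further compounds**
F1 | step 3 | 1-(6-hydroxy-2,4-dimethoxy-3-methylphenyl)ethan-1-one | CC(=O)c1c(O)cc(OC)c(C)c1OC
F2 | step 1 | 3,5-dimethoxy-4-methylaniline | COc1cc(N)cc(OC)c1C
F3 | step 1 | 3,5-dimethoxy-4-methylbenzenediazonium tetrafluoroborate | COc1cc([N+]#N)cc(OC)c1C.F[B-](F)(F)F
F4 | step 4 | 5-fluoro-2-methylbenzene-1,3-diol | Cc1c(O)cc(F)cc1O
F5 | step 4 | 1,3-bis(benzyloxy)-5-fluoro-2-methylbenzene | Cc1c(OCc2ccccc2)cc(F)cc1OCc1ccccc1
F6 | step 4 | 1-[2,4-bis(benzyloxy)-6-fluoro-3-methylphenyl]ethan-1-one | CC(=O)c1c(F)cc(OCc2ccccc2)c(C)c1OCc1ccccc1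
F7 | step 4 | 5,7-bis(benzyloxy)-2,2,6-trimethylchroman-4-one | Cc1c(OCc2ccccc2)cc2OC(C)(C)CC(=O)c2c1OCc1ccccc1
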